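**Retrosynthetic overview**
- Feature used: in each flavanone unit the ketone carbon (C4, C4'') sits on an arene carbon (C4a, C4a'') flanked by the free phenol (C5–OH, C5''–OH) and by the carbon bearing the ring oxygen (C8a–O1, C8a''–O1''), and that oxygen carries C2(H)(aryl)–C3H2. Rings C and F are therefore each the adduct of a salicylaldehyde C–H across an O-bound 1-arylvinyl group.
- Key disconnection: C3–C4 and C3''–C4'' (twofold enantioselective rhodium hydroacylation) lead from benzyl ether 21 back to the bis(salicylaldehyde) bis(1-arylvinyl ether) 20. Ring E is carried as a benzyl ether, not a silyl ether, so that it survives the fluoride step and leaves by hydrogenolysis at the end.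
- 20 comes from the bis(aryl benzoate) 17 by twofold Petasis methylenation, fluoride cleavage of two di-tert-butylsilylene-masked salicyl alcohols and MnO2 oxidation.
- 17 is assembled by Negishi coupling (C3'–C6'') of iodide 11 with bromo ester 8 and acylation with 4-(benzyloxy)benzoyl chloride; 8 and 11 both derive from benzyl ether 3, made from 2,4,6-trihydroxybenzaldehyde.
- Ring order: rings A, B, D and E are bought as arenes; the two pyranone rings C and F are closed last and together in step 16.

Key step: step 16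

Assumption: the C3'–C6'' biaryl axis (ortho groups OMe, OH, OMe and H) is taken as freely rotating at room temperature, since the target carries no axial descriptor.
Assumption: DTBM-SEGPHOS is used as the antipode that gives 2S,2''S; the sense of induction is not known for this substrate class, and is to be established in the first experiment.

**Route**

Step 1
Reactants: 1 2,4,6-trihydroxybenzaldehyde
Product: 2 2,6-dihydroxy-4-methoxybenzaldehyde
Conditions: Me2SO4 (1.0 equiv), K2CO3 (1.0 equiv), acetone, rt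
Reagents that add atoms: dimethyl sulfate, COS(=O)(=O)OC
Why: Williamson O-methylation with one equivalent of a hard methylating agent should go to the 4-hydroxyl, which is the most acidic (para to the formyl group) and is not held in the hydrogen bond to C=O, as is established for phloroglucinol aldehydes and ketones.

Step 2
Reactants: 2 2,6-dihydroxy-4-methoxybenzaldehyde
Product: 3 2-(benzyloxy)-6-hydroxy-4-methoxybenzaldehyde
Conditions: BnBr (1.05 equiv), K2CO3, acetone, reflux
Reagents that add atoms: benzyl bromide, BrCc1ccccc1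
Why: Williamson O-benzylation should stop at the mono-ether because the remaining ortho hydroxyl is then locked in the hydrogen bond to the formyl oxygen, and the symmetry of 2 makes either hydroxyl give the same product.

Step 3
Reactants: 3 2-(benzyloxy)-6-hydroxy-4-methoxybenzaldehyde
Product: 4 3-(benzyloxy)-2-(hydroxymethyl)-5-methoxyphenol
Conditions: NaBH4, THF/EtOH, 0 °C; aq NH4Cl
Reagents that add atoms: none
Why: Borohydride reduction of the aldehyde gives the salicyl alcohol, which is kept cold and neutral and carried on crude because such electron-rich ortho-hydroxybenzyl alcohols ionise easily to ortho-quinone methides.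

Step 4
Reactants: 4 3-(benzyloxy)-2-(hydroxymethyl)-5-methoxyphenol
Product: 5 5-(benzyloxy)-2,2-di-tert-butyl-7-methoxy-4H-benzo[d][1,3,2]dioxasiline
Conditions: tBu2Si(OTf)2, 2,6-lutidine, CH2Cl2, 0 °C
Reagents that add atoms: di-tert-butylsilyl bis(trifluoromethanesulfonate), CC(C)(C)[Si](OS(=O)(=O)C(F)(F)F)(OS(=O)(=O)C(F)(F)F)C(C)(C)C
Why: Silylene protection of the phenol and the benzylic alcohol as one six-membered di-tert-butylsilylene ring (silylation of a 1,3-related diol with the bis-triflate) masks the future salicylaldehyde in a form that is inert to hydrogenolysis, organozinc and titanium carbene chemistry and is removed by fluoride.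

Step 5
Reactants: 5 5-(benzyloxy)-2,2-di-tert-butyl-7-methoxy-4H-benzo[d][1,3,2]dioxasiline
Product: 6 2,2-di-tert-butyl-7-methoxy-4H-benzo[d][1,3,2]dioxasilin-5-ol
Conditions: H2 (1 atm), Pd/C, EtOAc, rt
Reagents that add atoms: none
Why: Hydrogenolysis of the aryl benzyl ether over Pd/C under neutral conditions frees the phenol that will become O1, and the silylene stays in place.

Step 6
Reactants: 6 2,2-di-tert-butyl-7-methoxy-4H-benzo[d][1,3,2]dioxasilin-5-ol; 7 3-bromo-4-methoxybenzoic acid
Product: 8 2,2-di-tert-butyl-7-methoxy-4H-benzo[d][1,3,2]dioxasilin-5-yl 3-bromo-4-methoxybenzoate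
Conditions: EDC·HCl, DMAP, CH2Cl2, rt
Reagents that add atoms: none
Why: Steglich esterification (carbodiimide activation of the acid, acyl transfer through DMAP) joins the phenol to the ring B acid only after the formyl group has been reduced and masked, so that no alkoxide is ever generated next to the aryl ester and acyl migration to the benzylic oxygen is excluded.

Step 7
Reactants: 3 2-(benzyloxy)-6-hydroxy-4-methoxybenzaldehyde
Product: 9 6-(benzyloxy)-2-hydroxy-3-iodo-4-methoxybenzaldehyde
Conditions: NIS (1.05 equiv), TFA (10 mol%), MeCN, 0 °C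
Reagents that add atoms: N-iodosuccinimide, O=C1CCC(=O)N1I
Why: Electrophilic aromatic iodination of 2-hydroxy-4,6-dialkoxy aryl carbonyl compounds takes place at the carbon between the chelated hydroxyl and the 4-methoxy group, which puts iodine at the future C6'' next to the future C5''–OH.

Step 8
Reactants: 9 6-(benzyloxy)-2-hydroxy-3-iodo-4-methoxybenzaldehyde
Product: 10 3-(benzyloxy)-2-(hydroxymethyl)-6-iodo-5-methoxyphenol
Conditions: NaBH4, THF/EtOH, 0 °C; aq NH4Cl
Reagents that add atoms: none
Why: Borohydride reduction as in step 3, the aryl iodide being inert to NaBH4.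

Step 9
Reactants: 10 3-(benzyloxy)-2-(hydroxymethyl)-6-iodo-5-methoxyphenol
Product: 11 5-(benzyloxy)-2,2-di-tert-butyl-8-iodo-7-methoxy-4H-benzo[d][1,3,2]dioxasiline
Conditions: tBu2Si(OTf)2, 2,6-lutidine, CH2Cl2, 0 °C
Reagents that add atoms: di-tert-butylsilyl bis(trifluoromethanesulfonate), CC(C)(C)[Si](OS(=O)(=O)C(F)(F)F)(OS(=O)(=O)C(F)(F)F)C(C)(C)C
Why: Silylene formation as in step 4 ties the hydroxyl next to iodine (future C5''–OH) to the benzylic oxygen and leaves the benzyl ether on the future O1''.

Step 10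
Reactants: 11 5-(benzyloxy)-2,2-di-tert-butyl-8-iodo-7-methoxy-4H-benzo[d][1,3,2]dioxasiline; 8 2,2-di-tert-butyl-7-methoxy-4H-benzo[d][1,3,2]dioxasilin-5-yl 3-bromo-4-methoxybenzoate
Product: 14 2,2-di-tert-butyl-7-methoxy-4H-benzo[d][1,3,2]dioxasilin-5-yl 3-[5-(benzyloxy)-2,2-di-tert-butyl-7-methoxy-4H-benzo[d][1,3,2]dioxasilin-8-yl]-4-methoxybenzoate, via arylmagnesium chloride 12 (not isolated), via arylzinc chloride 13 (not isolated)
Conditions: 11, iPrMgCl·LiCl, THF, −20 to 0 °C; ZnCl2; then 8, Pd(OAc)2 (5 mol%), SPhos (10 mol%), THF, 60 °C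
Reagents that add atoms: none
Why: Negishi coupling (iodine–magnesium exchange, transmetalation to zinc, cross-coupling with the aryl bromide at zerovalent palladium carrying a dialkylbiarylphosphine) is established for tri-ortho-substituted biaryls and leaves the aryl ester untouched because no base or hard nucleophile is present.

Step 11
Reactants: 14 biaryl ester with the ring D benzyl ether (name as in step 10)
Product: 15 2,2-di-tert-butyl-7-methoxy-4H-benzo[d][1,3,2]dioxasilin-5-yl 3-(2,2-di-tert-butyl-5-hydroxy-7-methoxy-4H-benzo[d][1,3,2]dioxasilin-8-yl)-4-methoxybenzoate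
Conditions: H2 (1 atm), Pd/C, EtOAc, rt
Reagents that add atoms: none
Why: Hydrogenolysis of the ring D benzyl ether frees the phenol that will become O1'', which is possible at this stage because no alkene or aryl halide is present yet.

Step 12
Reactants: 15 ring D phenol (name as in step 11); 16 4-(benzyloxy)benzoyl chloride
Product: 17 2,2-di-tert-butyl-7-methoxy-4H-benzo[d][1,3,2]dioxasilin-5-yl 3-(5-{[4-(benzyloxy)benzoyl]oxy}-2,2-di-tert-butyl-7-methoxy-4H-benzo[d][1,3,2]dioxasilin-8-yl)-4-methoxybenzoate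
Conditions: pyridine, DMAP (cat.), CH2Cl2, 0 °C to rt
Reagents that add atoms: none
Why: Acylation of the phenol by the aroyl chloride through the acylpyridinium ion, with a weak base that keeps the phenol protonated so that the neighbouring silylene has no phenoxide to migrate to.

Step 13
Reactants: 17 bis(aryl benzoate) (name as in step 12)
Product: 18 5-[(1-{3-[5-({1-[4-(benzyloxy)phenyl]vinyl}oxy)-2,2-di-tert-butyl-7-methoxy-4H-benzo[d][1,3,2]dioxasilin-8-yl]-4-methoxyphenyl}vinyl)oxy]-2,2-di-tert-butyl-7-methoxy-4H-benzo[d][1,3,2]dioxasiline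
Conditions: Cp2TiMe2 (5 equiv), toluene/THF, 70 °C, dark; filtration through basic Al2O3
Reagents that add atoms: dimethyltitanocene, C[Ti](C)(C1C=CC=C1)C1C=CC=C1
Why: Petasis methylenation, in which thermolysis of Cp2TiMe2 gives the titanocene methylidene that turns each aryl benzoate C=O into C=CH2 by cycloaddition and cycloreversion (a known conversion of aryl esters into aryl vinyl ethers), while ethers and silylenes are inert and the non-acidic work-up preserves the acid-labile products.

Step 14
Reactants: 18 bis(1-arylvinyl ether) bis(silylene) (name as in step 13)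
Product: 19 2-(hydroxymethyl)-3-[(1-{3-[2-hydroxy-3-(hydroxymethyl)-6-methoxy-4-({1-[4-(benzyloxy)phenyl]vinyl}oxy)phenyl]-4-methoxyphenyl}vinyl)oxy]-5-methoxyphenol
Conditions: TBAF (6 equiv), AcOH (6 equiv), THF, 0 °C to rt
Reagents that add atoms: none
Why: Fluoride cleaves both Si–O bonds of each silylene (desilylation), and the acetic acid buffer keeps the medium close to neutral so that neither the enol ethers are hydrolysed nor the liberated salicyl alcohols ionise, the tetraol being oxidised at once.

Step 15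
Reactants: 19 bis(salicyl alcohol) (name as in step 14)
Product: 20 2-hydroxy-6-[(1-{3-[3-formyl-2-hydroxy-6-methoxy-4-({1-[4-(benzyloxy)phenyl]vinyl}oxy)phenyl]-4-methoxyphenyl}vinyl)oxy]-4-methoxybenzaldehyde
Conditions: MnO2 (activated, excess), CH2Cl2, rt
Reagents that add atoms: none
Why: MnO2 oxidises benzylic alcohols selectively to aldehydes under neutral heterogeneous conditions, and each salicylaldehyde formed is protected from further oxidation by its hydrogen bond to the ortho phenol.

Step 16
Reactants: 20 bis(salicylaldehyde) bis(1-arylvinyl ether) (name as in step 15)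
Product: 21 (2S)-2-{3-[(2S)-2-[4-(benzyloxy)phenyl]-5-hydroxy-7-methoxy-4-oxo-3,4-dihydro-2H-chromen-6-yl]-4-methoxyphenyl}-5-hydroxy-7-methoxy-2,3-dihydro-4H-chromen-4-one
Conditions: [Rh(cod)2]BF4 (10 mol%), DTBM-SEGPHOS (11 mol%, whichever enantiomer leads to 2S,2''S), 2,6-di-tert-butyl-4-methylpyridine (20 mol%), 4 Å MS, THF, 50 °C
Reagents that add atoms: none
Why: Proposed new method: the cationic monovalent rhodium bisphosphine binds the enol ether alkene, inserts into the formyl C–H bond that the O5–H···O=C (O5''–H···O=C) hydrogen bond turns toward the tether, the resulting trivalent acyl rhodium hydride adds Rh–H across the 1,1-disubstituted alkene with hydride to C2 (C2'') and rhodium to the terminal CH2, and C–C reductive elimination from the seven-membered rhodacycle (Rh, C4, C4a, C8a, O1, C2, C3) joins C3 to C4. The closest known reaction type is the rhodium-catalysed enantioselective intramolecular hydroacylation of 1,1-disubstituted alkenes held ortho to an aryl aldehyde by a carbon or nitrogen tether, which gives six-membered aryl ketones with a stereocentre β to the carbonyl, whereas an oxygen-tethered 1-arylvinyl ether has not been shown. Ring C and ring F each close in the formal 6-endo-trig mode of hydroacylation, the two sites being remote and acting independently. C2 and C2'' are each set by the face of the alkene to which the ligand-bound rhodium hydride is delivered (catalyst control with the same sense at both sites), so the S,S isomer should dominate and the minor S,R and R,S diastereomers should be removable by chromatography. The step needs anti-Markovnikov insertion (chromanone, not 2-aryl-2-methylbenzofuran-3-one), which the 1,1-disubstitution secures because rhodium at C2 would be a tertiary alkyl, and it needs C–C reductive elimination to outrun decarbonylation and β-aryloxide elimination, which the tether oxygen and alkene filling the free coordination sites and the bulky electron-rich bisphosphine should favour. No phenoxide-forming base is present (the hindered pyridine only traps adventitious acid that would hydrolyse the enol ethers), because an O5-bound rhodium phenoxide chelate would hold the metal on the side of the acyl carbon away from the tether, where the alkene cannot reach it.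

Step 17
Reactants: 21 ring E benzyl ether of the target (name as in step 16)
Product: 22 (2S)-5-hydroxy-2-{3-[(2S)-5-hydroxy-2-(4-hydroxyphenyl)-7-methoxy-4-oxo-3,4-dihydro-2H-chromen-6-yl]-4-methoxyphenyl}-7-methoxy-2,3-dihydro-4H-chromen-4-one
Conditions: H2 (1 atm), Pd/C, EtOAc/THF, rt
Reagents that add atoms: none
Why: Hydrogenolysis of the aryl benzyl ether on ring E under neutral conditions releases the last phenol without touching the C2 and C2'' stereocentres, which epimerise only through base-induced ring opening.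

**Compound list**

1 | 2,4,6-trihydroxybenzaldehyde | O=Cc1c(O)cc(O)cc1O | starting material
2 | 2,6-dihydroxy-4-methoxybenzaldehyde | COc1cc(O)c(C=O)c(O)c1 | intermediate
3 | 2-(benzyloxy)-6-hydroxy-4-methoxybenzaldehyde | COc1cc(O)c(C=O)c(OCc2ccccc2)c1 | intermediate
4 | 3-(benzyloxy)-2-(hydroxymethyl)-5-methoxyphenol | COc1cc(O)c(CO)c(OCc2ccccc2)c1 | intermediate
5 | 5-(benzyloxy)-2,2-di-tert-butyl-7-methoxy-4H-benzo[d][1,3,2]dioxasiline | COc1cc(OCc2ccccc2)c2c(c1)O[Si](C(C)(C)C)(C(C)(C)C)OC2 | intermediate
6 | 2,2-di-tert-butyl-7-methoxy-4H-benzo[d][1,3,2]dioxasilin-5-ol | COc1cc(O)c2c(c1)O[Si](C(C)(C)C)(C(C)(C)C)OC2 | intermediate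
7 | 3-bromo-4-methoxybenzoic acid | COc1ccc(C(=O)O)cc1Br | starting material
8 | 2,2-di-tert-butyl-7-methoxy-4H-benzo[d][1,3,2]dioxasilin-5-yl 3-bromo-4-methoxybenzoate | COc1cc(OC(=O)c2ccc(OC)c(Br)c2)c2c(c1)O[Si](C(C)(C)C)(C(C)(C)C)OC2 | intermediate
9 | 6-(benzyloxy)-2-hydroxy-3-iodo-4-methoxybenzaldehyde | COc1cc(OCc2ccccc2)c(C=O)c(O)c1I | intermediate
10 | 3-(benzyloxy)-2-(hydroxymethyl)-6-iodo-5-methoxyphenol | COc1cc(OCc2ccccc2)c(CO)c(O)c1I | intermediate
11 | 5-(benzyloxy)-2,2-di-tert-butyl-8-iodo-7-methoxy-4H-benzo[d][1,3,2]dioxasiline | COc1cc(OCc2ccccc2)c2c(c1I)O[Si](C(C)(C)C)(C(C)(C)C)OC2 | intermediate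
12 | [5-(benzyloxy)-2,2-di-tert-butyl-7-methoxy-4H-benzo[d][1,3,2]dioxasilin-8-yl]magnesium chloride | COc1cc(OCc2ccccc2)c2c(c1[Mg]Cl)O[Si](C(C)(C)C)(C(C)(C)C)OC2 | intermediate (not isolated)
13 | [5-(benzyloxy)-2,2-di-tert-butyl-7-methoxy-4H-benzo[d][1,3,2]dioxasilin-8-yl]zinc chloride | COc1cc(OCc2ccccc2)c2c(c1[Zn]Cl)O[Si](C(C)(C)C)(C(C)(C)C)OC2 | intermediate (not isolated)
14 | 2,2-di-tert-butyl-7-methoxy-4H-benzo[d][1,3,2]dioxasilin-5-yl 3-[5-(benzyloxy)-2,2-di-tert-butyl-7-methoxy-4H-benzo[d][1,3,2]dioxasilin-8-yl]-4-methoxybenzoate | COc1cc(OC(=O)c2ccc(OC)c(-c3c(OC)cc(OCc4ccccc4)c4c3O[Si](C(C)(C)C)(C(C)(C)C)OC4)c2)c2c(c1)O[Si](C(C)(C)C)(C(C)(C)C)OC2 | intermediate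
15 | 2,2-di-tert-butyl-7-methoxy-4H-benzo[d][1,3,2]dioxasilin-5-yl 3-(2,2-di-tert-butyl-5-hydroxy-7-methoxy-4H-benzo[d][1,3,2]dioxasilin-8-yl)-4-methoxybenzoate | COc1cc(OC(=O)c2ccc(OC)c(-c3c(OC)cc(O)c4c3O[Si](C(C)(C)C)(C(C)(C)C)OC4)c2)c2c(c1)O[Si](C(C)(C)C)(C(C)(C)C)OC2 | intermediate
16 | 4-(benzyloxy)benzoyl chloride | O=C(Cl)c1ccc(OCc2ccccc2)cc1 | starting material
17 | 2,2-di-tert-butyl-7-methoxy-4H-benzo[d][1,3,2]dioxasilin-5-yl 3-(5-{[4-(benzyloxy)benzoyl]oxy}-2,2-di-tert-butyl-7-methoxy-4H-benzo[d][1,3,2]dioxasilin-8-yl)-4-methoxybenzoate | COc1cc(OC(=O)c2ccc(OC)c(-c3c(OC)cc(OC(=O)c4ccc(OCc5ccccc5)cc4)c4c3O[Si](C(C)(C)C)(C(C)(C)C)OC4)c2)c2c(c1)O[Si](C(C)(C)C)(C(C)(C)C)OC2 | intermediate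
18 | 5-[(1-{3-[5-({1-[4-(benzyloxy)phenyl]vinyl}oxy)-2,2-di-tert-butyl-7-methoxy-4H-benzo[d][1,3,2]dioxasilin-8-yl]-4-methoxyphenyl}vinyl)oxy]-2,2-di-tert-butyl-7-methoxy-4H-benzo[d][1,3,2]dioxasiline | COc1cc(OC(=C)c2ccc(OC)c(-c3c(OC)cc(OC(=C)c4ccc(OCc5ccccc5)cc4)c4c3O[Si](C(C)(C)C)(C(C)(C)C)OC4)c2)c2c(c1)O[Si](C(C)(C)C)(C(C)(C)C)OC2 | intermediate
19 | 2-(hydroxymethyl)-3-[(1-{3-[2-hydroxy-3-(hydroxymethyl)-6-methoxy-4-({1-[4-(benzyloxy)phenyl]vinyl}oxy)phenyl]-4-methoxyphenyl}vinyl)oxy]-5-methoxyphenol | COc1cc(O)c(CO)c(OC(=C)c2ccc(OC)c(-c3c(OC)cc(OC(=C)c4ccc(OCc5ccccc5)cc4)c(CO)c3O)c2)c1 | intermediate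
20 | 2-hydroxy-6-[(1-{3-[3-formyl-2-hydroxy-6-methoxy-4-({1-[4-(benzyloxy)phenyl]vinyl}oxy)phenyl]-4-methoxyphenyl}vinyl)oxy]-4-methoxybenzaldehyde | COc1cc(O)c(C=O)c(OC(=C)c2ccc(OC)c(-c3c(OC)cc(OC(=C)c4ccc(OCc5ccccc5)cc4)c(C=O)c3O)c2)c1 | intermediate
21 | (2S)-2-{3-[(2S)-2-[4-(benzyloxy)phenyl]-5-hydroxy-7-methoxy-4-oxo-3,4-dihydro-2H-chromen-6-yl]-4-methoxyphenyl}-5-hydroxy-7-methoxy-2,3-dihydro-4H-chromen-4-one | COc1cc(O)c2c(c1)O[C@H](c1ccc(OC)c(-c3c(OC)cc4c(c3O)C(=O)C[C@@H](c3ccc(OCc5ccccc5)cc3)O4)c1)CC2=O | intermediate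
22 | (2S)-5-hydroxy-2-{3-[(2S)-5-hydroxy-2-(4-hydroxyphenyl)-7-methoxy-4-oxo-3,4-dihydro-2H-chromen-6-yl]-4-methoxyphenyl}-7-methoxy-2,3-dihydro-4H-chromen-4-one | COc1cc(O)c2c(c1)O[C@H](c1ccc(OC)c(-c3c(OC)cc4c(c3O)C(=O)C[C@@H](c3ccc(O)cc3)O4)c1)CC2=O | target

**Step count**
Total: 17 steps. Longest linear sequence: 14 steps (steps 1–6 and 10–17, from compound 1).

**Steps most likely to fail**

Step 16. What may go wrong: decarbonylation of the acyl rhodium hydride, insertion with rhodium at C2 leading to the five-membered ketone, β-aryloxide elimination from the alkyl rhodium, acid-induced hydrolysis of the enol ethers, or insufficient facial selectivity at one of the two alkenes. Fallback (known chemistry; the C2–aryl bonds are made instead of C3–C4): twofold rhodium-catalysed asymmetric 1,4-addition of arylboron reagents to chromones. It uses no numbered intermediate (it starts beside the route, from purchased 5-hydroxy-7-methoxy-4H-chromen-4-one F1) and comes back to the route at compound 21. F1 is iodinated ortho to the chelated hydroxyl (I2, TlOAc, CH2Cl2) to 5-hydroxy-6-iodo-7-methoxy-4H-chromen-4-one F2. Suzuki–Miyaura coupling at the C–I bond with (5-bromo-2-methoxyphenyl)boronic acid (Pd(PPh3)4, Na2CO3, DME/H2O) gives 6-(5-bromo-2-methoxyphenyl)-5-hydroxy-7-methoxy-4H-chromen-4-one F3. Asymmetric 1,4-addition of [4-(benzyloxy)phenyl]boronic acid ([Rh(OH)(cod)]2 with an electron-poor MeO-BIPHEP-type bisphosphine of the antipode that gives 2S, toluene/H2O) gives (2S)-2-[4-(benzyloxy)phenyl]-6-(5-bromo-2-methoxyphenyl)-5-hydroxy-7-methoxy-2,3-dihydro-4H-chromen-4-one F4. Miyaura borylation (B2pin2, PdCl2(dppf), KOAc, dioxane) converts the aryl bromide into the pinacol boronate (2S)-2-[4-(benzyloxy)phenyl]-5-hydroxy-7-methoxy-6-[2-methoxy-5-(4,4,5,5-tetramethyl-1,3,2-dioxaborolan-2-yl)phenyl]-2,3-dihydro-4H-chromen-4-one F5. A second asymmetric 1,4-addition, of F5 to a further equivalent of F1 under the same rhodium catalyst, forms the C2–C1' bond and gives compound 21, which goes on to step 17.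

Step 10. What may go wrong: incomplete iodine–magnesium exchange at the electron-rich, doubly ortho-substituted iodide, protonation of the arylmetal, or slow coupling to the tri-ortho-substituted biaryl. Fallback: Suzuki–Miyaura coupling with the roles reversed (ring B as the boron nucleophile, ring D as the electrophile, no organomagnesium). It sets out from compound 8 and comes back at compound 14. Miyaura borylation of 8 (B2pin2, PdCl2(dppf), KOAc, dioxane, 80 °C) gives 2,2-di-tert-butyl-7-methoxy-4H-benzo[d][1,3,2]dioxasilin-5-yl 4-methoxy-3-(4,4,5,5-tetramethyl-1,3,2-dioxaborolan-2-yl)benzoate F6, which is coupled with iodide 11 (Pd(OAc)2, SPhos, anhydrous K3PO4, toluene, 90 °C) to give 14.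

Step 17. What may go wrong: hydrogenolysis of the benzylic C2–O1 and C2''–O1'' bonds (opening to dihydrochalcones) or reduction of the C4 ketones in competition with O-debenzylation. Fallback: non-reductive cleavage of the benzyl ether by BCl3 with pentamethylbenzene as the benzyl cation trap (CH2Cl2, −78 °C). It sets out from compound 21 and arrives directly at compound 22; no new compound is made.

**Further compounds**
F1 | step 16 | 5-hydroxy-7-methoxy-4H-chromen-4-one | COc1cc(O)c2c(c1)occc2=O
F2 | step 16 | 5-hydroxy-6-iodo-7-methoxy-4H-chromen-4-one | COc1cc2occc(=O)c2c(O)c1I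
F3 | step 16 | 6-(5-bromo-2-methoxyphenyl)-5-hydroxy-7-methoxy-4H-chromen-4-one | COc1cc2occc(=O)c2c(O)c1-c1cc(Br)ccc1OC
F4 | step 16 | (2S)-2-[4-(benzyloxy)phenyl]-6-(5-bromo-2-methoxyphenyl)-5-hydroxy-7-methoxy-2,3-dihydro-4H-chromen-4-one | COc1cc2c(c(O)c1-c1cc(Br)ccc1OC)C(=O)C[C@@H](c1ccc(OCc3ccccc3)cc1)O2
F5 | step 16 | (2S)-2-[4-(benzyloxy)phenyl]-5-hydroxy-7-methoxy-6-[2-methoxy-5-(4,4,5,5-tetramethyl-1,3,2-dioxaborolan-2-yl)phenyl]-2,3-dihydro-4H-chromen-4-one | COc1cc2c(c(O)c1-c1cc(B3OC(C)(C)C(C)(C)O3)ccc1OC)C(=O)C[C@@H](c1ccc(OCc3ccccc3)cc1)O2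
F6 | step 10 | 2,2-di-tert-butyl-7-methoxy-4H-benzo[d][1,3,2]dioxasilin-5-yl 4-methoxy-3-(4,4,5,5-tetramethyl-1,3,2-dioxaborolan-2-yl)benzoate | COc1cc(OC(=O)c2ccc(OC)c(B3OC(C)(C)C(C)(C)O3)c2)c2c(c1)O[Si](C(C)(C)C)(C(C)(C)C)OC2
F0 | step 17 | none | none
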